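Ring A, the quinone that carries the 2-(2-methoxyphenyl)ethyl chain (C1=O, C2–OH, C3–CH3, C4=O, C5–ring B, C6–chain), is built from two three-carbon units, C4–C5–C6 and C1–C2–C3. The key step is a [3+3] Michael–Claisen–sulfoxide-elimination cascade between a 3-alkylidenebenzofuran-2(3H)-one (lactone carbonyl = C4, ring carbon = C5, exocyclic carbon = C6; lactone oxygen = the ring B oxygen ortho to the biaryl bond) and 1-(phenylsulfinyl)butan-2-one. It forms C6–C1 and C4–C3, delivers ring A as a 2-methylresorcinol, creates the tetra-ortho-substituted biaryl axis without cross-coupling and frees the ring B phenol. It exploits the meta C2/C4 oxygens flanking C3–CH3 and that ortho oxygen; a double Fremy oxidation finishes.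

Key step: step 7

Remark: the target has no stereocentre and its hindered biaryl axis carries no descriptor, so all biaryls are made as racemates; 1-(3-bromopropyl)-2-methoxybenzene (7) is taken as a catalogue compound.

Step 1
Reactants: 1 3,5-dimethoxy-4-methylbenzaldehyde; 2 diethyl benzylphosphonate
Product: 4 (E)-1,3-dimethoxy-2-methyl-5-(2-phenylethenyl)benzene, via sodium phosphonate carbanion 3 (not isolated)
Conditions: NaH, THF, 0 → 60 °C
Reagents that add atoms: none
Why: Horner–Wadsworth–Emmons olefination of an aromatic aldehyde with a benzylic phosphonate carbanion should give the E-stilbene, and the alkene geometry is of no consequence because the double bond is hydrogenated in the next step.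

Step 2
Reactants: 4 (E)-1,3-dimethoxy-2-methyl-5-(2-phenylethenyl)benzene
Product: 5 1,3-dimethoxy-2-methyl-5-(2-phenylethyl)benzene
Conditions: H2 (1 atm), Pd/C (10 wt %), EtOAc, rt
Reagents that add atoms: none
Why: Heterogeneous catalytic hydrogenation should saturate the stilbene double bond without touching the aryl methyl ethers.

Step 3
Reactants: 5 1,3-dimethoxy-2-methyl-5-(2-phenylethyl)benzene
Product: 6 2-methyl-5-(2-phenylethyl)benzene-1,3-diol
Conditions: BBr3 (3 equiv), CH2Cl2, −78 °C → rt; then H2O
Reagents that add atoms: none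
Why: Lewis acid cleavage of both aryl methyl ethers (BBr3 demethylation) is placed here, before the anisole unit that must survive is brought in.

Step 4
Reactants: 7 1-(3-bromopropyl)-2-methoxybenzene; 8 diethyl oxalate
Product: 10 ethyl 5-(2-methoxyphenyl)-2-oxopentanoate, via Grignard reagent 9 (not isolated)
Conditions: Mg, I2 (cat.), THF, 40 °C; then into 8 (3 equiv), THF, −78 °C; 1 M HCl
Reagents that add atoms: none
Why: Grignard acylation by inverse addition to excess diethyl oxalate at low temperature should stop at the α-keto ester, because the tetrahedral magnesium alkoxide does not collapse before the quench.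

Step 5
Reactants: 6 2-methyl-5-(2-phenylethyl)benzene-1,3-diol; 10 ethyl 5-(2-methoxyphenyl)-2-oxopentanoate
Product: 13 (3Z)-6-hydroxy-3-[3-(2-methoxyphenyl)propylidene]-7-methyl-4-(2-phenylethyl)-1-benzofuran-2(3H)-one, via Friedel–Crafts hydroxy ester 11 (not isolated), via 3-hydroxy lactone 12 (not isolated)
Conditions: p-TsOH·H2O (0.2 equiv), toluene, reflux, Dean–Stark
Reagents that add atoms: none
Why: Acid-catalysed Friedel–Crafts hydroxyalkylation of the resorcinol at one of its two equivalent free positions (ortho and para to the hydroxy groups) by the keto carbonyl, lactonisation with the neighbouring phenol and E1 dehydration toward the only β-CH2 should give the alkylidene lactone as the Z isomer, in which the side chain avoids the C4 phenethyl group; the anisole ring of 10 could cyclise only meta to its methoxy group and is outcompeted.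

Step 6
Reactants: 14 methyl phenyl sulfoxide (racemic); 15 ethyl propanoate
Product: 17 1-(phenylsulfinyl)butan-2-one (racemic), via lithiated sulfoxide 16 (not isolated)
Conditions: LiN(i-Pr)2 (2.1 equiv), THF, −78 °C; then 15, −78 → 0 °C; 1 M HCl
Reagents that add atoms: none
Why: Claisen-type acylation of the α-sulfinyl carbanion by the ester should give the β-keto sulfoxide, the second equivalent of base being taken up by the acidic product so that no double acylation occurs.

Step 7
Reactants: 13 (3Z)-6-hydroxy-3-[3-(2-methoxyphenyl)propylidene]-7-methyl-4-(2-phenylethyl)-1-benzofuran-2(3H)-one; 17 1-(phenylsulfinyl)butan-2-one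
Product: 20 6-[2-(2-methoxyphenyl)ethyl]-3,3'-dimethyl-6'-(2-phenylethyl)biphenyl-2,2',4,4'-tetrol, via Michael adduct 18 (not isolated), via sulfinyl cyclohexanedione 19 (not isolated)
Conditions: KOt-Bu (1.2 equiv), THF/t-BuOH, Ar, 0 → 25 °C; then 65 °C; 1 M HCl
Reagents that add atoms: none
Why: The most acidic carbon of 17 (between sulfinyl and carbonyl) adds 1,4 to the exocyclic carbon of 13 (Michael addition, bond C6–C1 of ring A, driven by the aromatic 2-oxidobenzofuran), the ethyl-side enolate of the same ketone then attacks the lactone carbonyl in a Dieckmann-type Claisen acylation (6-(enolendo)-exo-trig, bond C4–C3) that expels the ring B phenoxide, and syn-elimination of benzenesulfenic acid from the α-sulfinyl ketone at 65 °C followed by enolisation gives the resorcinol ring. The closest known reactions are the β-keto sulfoxide phenol annulation of enones (Michael, aldol, sulfoxide elimination) and the Michael–Claisen synthesis of cyclohexane-1,3-diones from ketones and α,β-unsaturated esters. Regiochemistry is fixed by the substrate: only the sulfinyl carbon is nucleophilic enough for the conjugate addition, and afterwards only the ethyl-side carbon can reach the lactone carbonyl through a six-membered transition state (the other carbanions would close four-membered rings), so CH3 ends on C3 and H on C1. The stereocentres formed on the way (C5, C6, C1 and sulfur) arise as mixtures and are all erased by the elimination and aromatisation, and the new biaryl axis is racemic. The step needs 1,4- over 1,2-addition and C- over O-acylation; the soft doubly stabilised carbanion and the alkylidene lactone secure the first, and reversible enol-lactone formation under base against irreversible aromatisation of the C-acylated dione secures the second.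

Step 8
Reactants: 20 6-[2-(2-methoxyphenyl)ethyl]-3,3'-dimethyl-6'-(2-phenylethyl)biphenyl-2,2',4,4'-tetrol
Product: 21 2-hydroxy-5-[4-hydroxy-5-methyl-3,6-dioxo-2-(2-phenylethyl)cyclohexa-1,4-dien-1-yl]-6-[2-(2-methoxyphenyl)ethyl]-3-methylcyclohexa-2,5-diene-1,4-dione
Conditions: (KSO3)2NO (5 equiv), aq. KH2PO4, acetone, 0 °C → rt
Reagents that add atoms: potassium nitrosodisulfonate (Fremy's salt) [O]N(S(=O)(=O)[O-])S(=O)(=O)[O-].[K+].[K+]
Why: Teuber oxidation with Fremy's radical should convert each resorcinol ring at its single free position (para to one hydroxy group, ortho to the other) into the 2-hydroxy-1,4-benzoquinone, and para or ortho attack lead to the same tautomeric hydroxyquinone, so no regiochemical issue arises.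

Compound list
1 | 3,5-dimethoxy-4-methylbenzaldehyde | COc1cc(C=O)cc(OC)c1C | starting material
2 | diethyl benzylphosphonate | CCOP(=O)(Cc1ccccc1)OCC | starting material
3 | sodium salt of the diethyl benzylphosphonate carbanion | CCOP(=O)(OCC)[CH-]c1ccccc1.[Na+] | intermediate
4 | (E)-1,3-dimethoxy-2-methyl-5-(2-phenylethenyl)benzene | COc1cc(/C=C/c2ccccc2)cc(OC)c1C | intermediate
5 | 1,3-dimethoxy-2-methyl-5-(2-phenylethyl)benzene | COc1cc(CCc2ccccc2)cc(OC)c1C | intermediate
6 | 2-methyl-5-(2-phenylethyl)benzene-1,3-diol | Cc1c(O)cc(CCc2ccccc2)cc1O | intermediate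
7 | 1-(3-bromopropyl)-2-methoxybenzene | COc1ccccc1CCCBr | starting material
8 | diethyl oxalate | CCOC(=O)C(=O)OCC | starting material
9 | [3-(2-methoxyphenyl)propyl]magnesium bromide | COc1ccccc1CCC[Mg]Br | intermediate
10 | ethyl 5-(2-methoxyphenyl)-2-oxopentanoate | CCOC(=O)C(=O)CCCc1ccccc1OC | intermediate
11 | ethyl 2-[2,4-dihydroxy-3-methyl-6-(2-phenylethyl)phenyl]-2-hydroxy-5-(2-methoxyphenyl)pentanoate (racemic) | CCOC(=O)C(O)(CCCc1ccccc1OC)c1c(O)c(C)c(O)cc1CCc1ccccc1 | intermediate
12 | 3,6-dihydroxy-3-[3-(2-methoxyphenyl)propyl]-7-methyl-4-(2-phenylethyl)-1-benzofuran-2(3H)-one (racemic) | O=C1Oc2c(C)c(O)cc(CCc3ccccc3)c2C1(O)CCCc1ccccc1OC | intermediate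
13 | (3Z)-6-hydroxy-3-[3-(2-methoxyphenyl)propylidene]-7-methyl-4-(2-phenylethyl)-1-benzofuran-2(3H)-one | O=C1Oc2c(C)c(O)cc(CCc3ccccc3)c2/C1=C/CCc1ccccc1OC | intermediate
14 | methyl phenyl sulfoxide (racemic) | CS(=O)c1ccccc1 | starting material
15 | ethyl propanoate | CCC(=O)OCC | starting material
16 | [(phenylsulfinyl)methyl]lithium | [Li]CS(=O)c1ccccc1 | intermediate
17 | 1-(phenylsulfinyl)butan-2-one (racemic) | CCC(=O)CS(=O)c1ccccc1 | intermediate
18 | 3-[1-(2-methoxyphenyl)-5-oxo-4-(phenylsulfinyl)heptan-3-yl]-6-hydroxy-7-methyl-4-(2-phenylethyl)-1-benzofuran-2(3H)-one (diastereomer mixture) | CCC(=O)C(S(=O)c1ccccc1)C(CCc1ccccc1OC)C1C(=O)Oc2c(C)c(O)cc(CCc3ccccc3)c21 | intermediate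
19 | 4-[2,4-dihydroxy-3-methyl-6-(2-phenylethyl)phenyl]-5-[2-(2-methoxyphenyl)ethyl]-2-methyl-6-(phenylsulfinyl)cyclohexane-1,3-dione (diastereomer mixture) | CC1C(=O)C(S(=O)c2ccccc2)C(CCc2ccccc2OC)C(c2c(CCc3ccccc3)cc(O)c(C)c2O)C1=O | intermediate
20 | 6-[2-(2-methoxyphenyl)ethyl]-3,3'-dimethyl-6'-(2-phenylethyl)biphenyl-2,2',4,4'-tetrol (racemic axis) | COc1ccccc1CCc1cc(O)c(C)c(O)c1-c1c(CCc2ccccc2)cc(O)c(C)c1O | intermediate
21 | 2-hydroxy-5-[4-hydroxy-5-methyl-3,6-dioxo-2-(2-phenylethyl)cyclohexa-1,4-dien-1-yl]-6-[2-(2-methoxyphenyl)ethyl]-3-methylcyclohexa-2,5-diene-1,4-dione | COc1ccccc1CCC1=C(C2=C(CCc3ccccc3)C(=O)C(O)=C(C)C2=O)C(=O)C(C)=C(O)C1=O | target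

Total step count: 8. Longest linear sequence: 6 steps (1, 2, 3, 5, 7, 8).

Steps most likely to fail

Step 7. The Michael adduct may rest as its stabilised anion with the lactone enolised, so that the Claisen closure does not start. The base may instead deprotonate the phenol or the γ-position of 13 and stall the conjugate addition. The sulfenic acid released may sulfenylate the electron-rich product. The fallback sets out from 13 and separates ring formation from the adjustment of oxidation level. Michael–Claisen annulation with methyl 3-oxopentanoate (NaOMe, MeOH, reflux), which forms the same two bonds, should give methyl 5-[2,4-dihydroxy-3-methyl-6-(2-phenylethyl)phenyl]-6-[2-(2-methoxyphenyl)ethyl]-3-methyl-2,4-dioxocyclohexane-1-carboxylate F1. Aqueous NaOH at reflux should hydrolyse and decarboxylate it to 4-[2,4-dihydroxy-3-methyl-6-(2-phenylethyl)phenyl]-5-[2-(2-methoxyphenyl)ethyl]-2-methylcyclohexane-1,3-dione F2. Catalytic dehydrogenation of F2 (Pd/C, mesitylene, reflux) aromatises the dione to the resorcinol and comes back to the route at 20.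

Step 5. A second molecule of 6 may trap the benzylic cation or add to the alkylidene lactone once it has formed, and the dehydration may stop at the tertiary alcohol. The fallback sets out from 6 and makes the exocyclic double bond by condensation instead. Hydroxyalkylation with glyoxylic acid (aq. NaOH, then HCl) should give 3,6-dihydroxy-7-methyl-4-(2-phenylethyl)-1-benzofuran-2(3H)-one F3. Reduction of the benzylic hydroxy group (SnCl2, HCl, AcOH) should give 6-hydroxy-7-methyl-4-(2-phenylethyl)-1-benzofuran-2(3H)-one F4. Knoevenagel condensation of F4 (piperidine, EtOH) with 3-(2-methoxyphenyl)propanal F5, made from 7 by Kornblum oxidation (DMSO, NaHCO3, 110 °C), comes back to the route at 13.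

Step 8. Phenoxy radicals may couple between molecules, the second ring may be oxidised incompletely, and the hydroxyquinone anion may be degraded by excess oxidant. The fallback sets out from 20 and introduces the para heteroatom by electrophilic substitution. Nitrosation at the two free ring positions (NaNO2, AcOH, H2O, 0 °C) should give 6-[2-(2-methoxyphenyl)ethyl]-3,3'-dimethyl-5,5'-dinitroso-6'-(2-phenylethyl)biphenyl-2,2',4,4'-tetrol F6. Reduction (Na2S2O4, aq. EtOH) should give 5,5'-diamino-6-[2-(2-methoxyphenyl)ethyl]-3,3'-dimethyl-6'-(2-phenylethyl)biphenyl-2,2',4,4'-tetrol F7. Oxidation with FeCl3 in dilute HCl gives the quinone imines, whose hydrolysis comes back to the route at 21.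

Further compounds
F1 | step 7 | methyl 5-[2,4-dihydroxy-3-methyl-6-(2-phenylethyl)phenyl]-6-[2-(2-methoxyphenyl)ethyl]-3-methyl-2,4-dioxocyclohexane-1-carboxylate (diastereomer mixture) | COC(=O)C1C(=O)C(C)C(=O)C(c2c(CCc3ccccc3)cc(O)c(C)c2O)C1CCc1ccccc1OC
F2 | step 7 | 4-[2,4-dihydroxy-3-methyl-6-(2-phenylethyl)phenyl]-5-[2-(2-methoxyphenyl)ethyl]-2-methylcyclohexane-1,3-dione (diastereomer mixture) | CC1C(=O)CC(CCc2ccccc2OC)C(c2c(CCc3ccccc3)cc(O)c(C)c2O)C1=O
F3 | step 5 | 3,6-dihydroxy-7-methyl-4-(2-phenylethyl)-1-benzofuran-2(3H)-one (racemic) | O=C1Oc2c(C)c(O)cc(CCc3ccccc3)c2C1O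
F4 | step 5 | 6-hydroxy-7-methyl-4-(2-phenylethyl)-1-benzofuran-2(3H)-one | O=C1Cc2c(CCc3ccccc3)cc(O)c(C)c2O1
F5 | step 5 | 3-(2-methoxyphenyl)propanal | COc1ccccc1CCC=O
F6 | step 8 | 6-[2-(2-methoxyphenyl)ethyl]-3,3'-dimethyl-5,5'-dinitroso-6'-(2-phenylethyl)biphenyl-2,2',4,4'-tetrol | COc1ccccc1CCc1c(N=O)c(O)c(C)c(O)c1-c1c(CCc2ccccc2)c(N=O)c(O)c(C)c1O
F7 | step 8 | 5,5'-diamino-6-[2-(2-methoxyphenyl)ethyl]-3,3'-dimethyl-6'-(2-phenylethyl)biphenyl-2,2',4,4'-tetrol | COc1ccccc1CCc1c(N)c(O)c(C)c(O)c1-c1c(CCc2ccccc2)c(N)c(O)c(C)c1O
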